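**Plan**
- Retrosynthesis: the three protecting groups come off last. The phenol ring (arene C1 = CH2 link, C3 = diol chain, C4 = OH) is then cut at arene C2–C3 and C4–C5. This gives a 5-substituted 2-pyrone (pyrone C5 → arene C1, C6 → C2, C3 → C5, C4 → C6) and a siloxyalkyne whose two carbons become arene C3 and C4.
- The pyrone-bearing core is cut at the quaternary C2–CH2 bond (O-benzyl furanone ester + 5-(bromomethyl)-2-pyrone). The furanone is cut at C2–C3 and the lactone C–O (phenylpyruvic acid + methyl glyoxylate).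
- Forward: the butenolide ring is made first (aldol/lactonization), the pyronylmethyl arm is joined by alkylation, and the benzene ring is formed late by [4+2] cycloaddition and loss of CO2, which also joins the side chain.
- Stereochemistry: C2 (R) is set by chiral phase-transfer alkylation; the carbinol centre (S) comes unchanged from (S)-α-hydroxy-γ-butyrolactone (L-malic acid series).

Key step: step 11

Assumption: which antipode of the phase-transfer catalyst delivers (2R) is to be fixed by a test run; the route is written for that one, and both antipodes are commercial.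

**Route**

Step 1
Reactants: 1 coumalic acid
Product: 2 5-(hydroxymethyl)-2H-pyran-2-one
Conditions: BH3·THF (1.2 equiv), THF, 0 → 23 °C; aqueous work-up
Reagents that add atoms: none
Why: Chemoselective borane reduction, since BH3 reduces a free carboxylic acid through its acyloxyborane much faster than it attacks the electron-poor conjugated pyrone lactone.

Step 2
Reactants: 2 5-(hydroxymethyl)-2H-pyran-2-one
Product: 3 5-(bromomethyl)-2H-pyran-2-one
Conditions: CBr4, PPh3, CH2Cl2, 0 °C
Reagents that add atoms: carbon tetrabromide, BrC(Br)(Br)Br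
Why: The Appel reaction converts the primary allylic alcohol into the bromide under neutral conditions that the base-sensitive pyrone tolerates.

Step 3
Reactants: 4 phenylpyruvic acid; 5 methyl glyoxylate (freshly distilled monomer)
Product: 7 methyl 4-hydroxy-5-oxo-3-phenyl-2,5-dihydrofuran-2-carboxylate (racemic), via aldol adduct 6 (not isolated)
Conditions: Et3N (2.2 equiv), THF, 0 → 23 °C; 1 M HCl work-up; then p-TsOH·H2O (5 mol %), PhMe, 80 °C
Reagents that add atoms: none
Why: Aldol addition of the enol(ate) of the α-keto acid to the non-enolizable glyoxylate aldehyde and acid-catalysed lactonization (the classical isotetronic acid synthesis) should give the furanone, whose C2 centre forms racemic and is planarized again in step 5.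

Step 4
Reactants: 7 methyl 4-hydroxy-5-oxo-3-phenyl-2,5-dihydrofuran-2-carboxylate (racemic)
Product: 8 methyl 4-(benzyloxy)-5-oxo-3-phenyl-2,5-dihydrofuran-2-carboxylate (racemic)
Conditions: BnOH, PPh3, DIAD, THF, 0 → 23 °C
Reagents that add atoms: benzyl alcohol, OCc1ccccc1
Why: The Mitsunobu reaction alkylates the acidic enol (a vinylogous carboxylic acid) on oxygen without base, so the C2–H is neither deprotonated nor benzylated.

Step 5
Reactants: 8 methyl 4-(benzyloxy)-5-oxo-3-phenyl-2,5-dihydrofuran-2-carboxylate (racemic); 3 5-(bromomethyl)-2H-pyran-2-one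
Product: 9 methyl (2R)-4-(benzyloxy)-5-oxo-2-[(6-oxo-6H-pyran-3-yl)methyl]-3-phenyl-2,5-dihydrofuran-2-carboxylate
Conditions: 3 (1.2 equiv), 4,4-dibutyl-2,6-bis(3,4,5-trifluorophenyl)-4,5-dihydro-3H-dinaphtho[2,1-c:1',2'-e]azepinium bromide (5 mol %, enantiomer as required for (2R)-9), K2CO3 (powder, 3 equiv), PhMe, −20 °C
Reagents that add atoms: none
Why: Proposed new method: solid K2CO3 should deprotonate the doubly activated C2–H (α to the ester, γ of the butenolide) to a planar 2-furanolate whose tight ion pair with the C2-symmetric chiral ammonium cation shields one face, so that SN2 attack on the allylic bromide at C2 (the site that restores the phenyl-conjugated butenolide) sets the quaternary centre; the closest known reactions are asymmetric phase-transfer alkylations of α-acyloxymalonates, α-substituted β-keto esters and 5H-oxazol-4-ones that create oxygen-bearing quaternary centres, not yet shown for a 5-alkoxycarbonyl furan-2(5H)-one.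

Step 6
Reactants: 10 (3S)-3-hydroxyoxolan-2-one ((S)-α-hydroxy-γ-butyrolactone)
Product: 11 (3S)-4-methylpentane-1,3,4-triol
Conditions: MeMgBr (4 equiv), THF, 0 → 23 °C; sat. NH4Cl
Reagents that add atoms: methylmagnesium bromide, C[Mg]Br
Why: Double Grignard addition to the lactone carbonyl (after deprotonation of the hydroxyl) opens the ring to the tertiary carbinol, and the stereocentre is not touched and is retained as with α-hydroxy esters in general.

Step 7
Reactants: 11 (3S)-4-methylpentane-1,3,4-triol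
Product: 12 2-[(4S)-2,2,5,5-tetramethyl-1,3-dioxolan-4-yl]ethan-1-ol
Conditions: 2,2-dimethoxypropane, p-TsOH·H2O (2 mol %), acetone, 23 °C
Reagents that add atoms: 2,2-dimethoxypropane, COC(C)(C)OC
Why: Acid-catalysed transketalization should favour the five-membered dioxolane of the vicinal secondary/tertiary diol over the six-membered dioxane, leaving the primary alcohol free.

Step 8
Reactants: 12 2-[(4S)-2,2,5,5-tetramethyl-1,3-dioxolan-4-yl]ethan-1-ol
Product: 13 2-[(4S)-2,2,5,5-tetramethyl-1,3-dioxolan-4-yl]acetaldehyde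
Conditions: TEMPO (10 mol %), PhI(OAc)2 (1.1 equiv), CH2Cl2, 23 °C
Reagents that add atoms: none
Why: Oxoammonium-mediated (TEMPO) oxidation stops at the aldehyde and is mild enough for the acetonide and the β-oxygenated aldehyde.

Step 9
Reactants: 13 2-[(4S)-2,2,5,5-tetramethyl-1,3-dioxolan-4-yl]acetaldehyde
Product: 14 (4S)-2,2,5,5-tetramethyl-4-(prop-2-yn-1-yl)-1,3-dioxolane
Conditions: dimethyl (1-diazo-2-oxopropyl)phosphonate, K2CO3, MeOH, 0 → 23 °C
Reagents that add atoms: dimethyl (1-diazo-2-oxopropyl)phosphonate, COP(=O)(OC)C(=[N+]=[N-])C(C)=O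
Why: The Ohira–Bestmann form of the Seyferth–Gilbert homologation turns the aldehyde into the terminal alkyne under carbonate conditions that do not eliminate the β-alkoxy group.

Step 10
Reactants: 14 (4S)-2,2,5,5-tetramethyl-4-(prop-2-yn-1-yl)-1,3-dioxolane
Product: 17 triisopropyl({3-[(4S)-2,2,5,5-tetramethyl-1,3-dioxolan-4-yl]prop-1-yn-1-yl}oxy)silane, via lithium acetylide 15 (not isolated), via lithium ynolate 16 (not isolated)
Conditions: LiN(SiMe3)2 (2.2 equiv), t-BuOOH (1.1 equiv, anhydrous in decane), THF, −78 → 0 °C; then i-Pr3SiOTf, −78 → 0 °C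
Reagents that add atoms: tert-butyl hydroperoxide, CC(C)(C)OO; triisopropylsilyl trifluoromethanesulfonate, CC(C)[Si](OS(=O)(=O)C(F)(F)F)(C(C)C)C(C)C
Why: Oxidation of the lithium acetylide by lithium tert-butyl peroxide gives the ynolate, which the bulky silyl triflate captures on oxygen to give an isolable triisopropylsilyl ynol ether (established siloxyalkyne synthesis from terminal alkynes).

Step 11
Reactants: 9 methyl (2R)-4-(benzyloxy)-5-oxo-2-[(6-oxo-6H-pyran-3-yl)methyl]-3-phenyl-2,5-dihydrofuran-2-carboxylate; 17 triisopropyl({3-[(4S)-2,2,5,5-tetramethyl-1,3-dioxolan-4-yl]prop-1-yn-1-yl}oxy)silane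
Product: 19 methyl (2R)-4-(benzyloxy)-5-oxo-3-phenyl-2-{[3-{[(4S)-2,2,5,5-tetramethyl-1,3-dioxolan-4-yl]methyl}-4-[(triisopropylsilyl)oxy]phenyl]methyl}-2,5-dihydrofuran-2-carboxylate, via bridged bicyclic lactone 18 (not isolated)
Conditions: 17 (1.5 equiv), AgN(SO2CF3)2 (10 mol %), 2,6-di-tert-butylpyridine (20 mol %), 4 Å MS, ClCH2CH2Cl, 23 → 60 °C
Reagents that add atoms: none
Why: Proposed new method: the silver salt should bind the pyrone carbonyl of 9 and make C6 (the vinylogous acyl terminus next to the ring oxygen) electrophilic enough for the chain-bearing β-carbon of 17 to attack it, giving a silyl ketenium/metal dienolate pair that closes by bonding of dienolate C3 to the ketenium carbon, so that overall an asynchronous inverse-electron-demand [4+2] cycloaddition gives bridged lactone 18, which loses CO2 by retro-[4+2] to the arene. The closest known reactions are the thermal cycloaddition/decarboxylation of coumalates with ynamines, ketene acetals and enol ethers, the AgN(SO2CF3)2-catalysed formal inverse-demand Diels–Alder reaction of siloxyalkynes with 1,2-diazines (loss of N2) and their Michael-initiated [2+2] additions to enones; a 5-alkyl-2-pyrone with a siloxyalkyne has not been shown. The carbocycle closes as a six-membered ring through the second C–C bond of the [4+2] (formally 6-exo-dig attack of the dienolate carbon on the ketenium carbon, suprafacial closure in the concerted limit), and the CO2 bridge then leaves to aromatize it. No stereocentre is created: the two bridgehead centres of 18 are transient and vanish on aromatization, and C2 and the dioxolane carbon lie outside the reacting atoms. Only regioselectivity is needed (chain-bearing alkyne carbon to pyrone C6, oxygen-bearing carbon to C3), and it follows from pairing the nucleophilic alkyne carbon with the most electrophilic pyrone position, which places the silyloxy group para to the CH2 link and ortho to the chain. The tetrasubstituted, phenyl-bearing butenolide alkene is too hindered to compete as an acceptor.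

Step 12
Reactants: 19 methyl (2R)-4-(benzyloxy)-5-oxo-3-phenyl-2-{[3-{[(4S)-2,2,5,5-tetramethyl-1,3-dioxolan-4-yl]methyl}-4-[(triisopropylsilyl)oxy]phenyl]methyl}-2,5-dihydrofuran-2-carboxylate
Product: 20 methyl (2R)-4-(benzyloxy)-2-{[3-[(2S)-2,3-dihydroxy-3-methylbutyl]-4-[(triisopropylsilyl)oxy]phenyl]methyl}-5-oxo-3-phenyl-2,5-dihydrofuran-2-carboxylate
Conditions: AcOH/H2O (4:1), 50 °C
Reagents that add atoms: none
Why: Acid-catalysed ketal hydrolysis is run while the phenol is still silylated, so the tertiary carbinol cannot cyclize onto a free phenol, and the aryl silyl ether, benzyl enol ether and esters should be stable to aqueous acetic acid.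

Step 13
Reactants: 20 methyl (2R)-4-(benzyloxy)-2-{[3-[(2S)-2,3-dihydroxy-3-methylbutyl]-4-[(triisopropylsilyl)oxy]phenyl]methyl}-5-oxo-3-phenyl-2,5-dihydrofuran-2-carboxylate
Product: 21 methyl (2R)-4-(benzyloxy)-2-{[3-[(2S)-2,3-dihydroxy-3-methylbutyl]-4-hydroxyphenyl]methyl}-5-oxo-3-phenyl-2,5-dihydrofuran-2-carboxylate
Conditions: Bu4NF (1.2 equiv), AcOH (1.2 equiv), THF, 0 °C
Reagents that add atoms: none
Why: Fluoride-mediated desilylation of the aryl silyl ether, buffered with acetic acid so that the lactone and methyl ester are not exposed to basic fluoride.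

Step 14
Reactants: 21 methyl (2R)-4-(benzyloxy)-2-{[3-[(2S)-2,3-dihydroxy-3-methylbutyl]-4-hydroxyphenyl]methyl}-5-oxo-3-phenyl-2,5-dihydrofuran-2-carboxylate
Product: 22 methyl (2R)-2-{[3-[(2S)-2,3-dihydroxy-3-methylbutyl]-4-hydroxyphenyl]methyl}-4-hydroxy-5-oxo-3-phenyl-2,5-dihydrofuran-2-carboxylate
Conditions: H2 (1 atm), Pd/C (10% Pd on carbon), EtOAc, 23 °C
Reagents that add atoms: none
Why: Hydrogenolysis of the benzyl enol ether over palladium should free the enol, while the tetrasubstituted conjugated butenolide alkene and the arenes are not reduced at 1 atm.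

**Compound list**
1 | coumalic acid (2-oxo-2H-pyran-5-carboxylic acid) | O=C(O)C1=COC(=O)C=C1 | starting material
2 | 5-(hydroxymethyl)-2H-pyran-2-one | OCC1=COC(=O)C=C1 | intermediate
3 | 5-(bromomethyl)-2H-pyran-2-one | BrCC1=COC(=O)C=C1 | intermediate
4 | phenylpyruvic acid | O=C(O)C(=O)Cc1ccccc1 | starting material
5 | methyl glyoxylate | COC(=O)C=O | starting material
6 | 4-hydroxy-5-methoxy-2,5-dioxo-3-phenylpentanoic acid (aldol adduct, racemic diastereomer mixture) | COC(=O)C(O)C(c1ccccc1)C(=O)C(=O)O | intermediate (not isolated)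
7 | methyl 4-hydroxy-5-oxo-3-phenyl-2,5-dihydrofuran-2-carboxylate (racemic) | COC(=O)C1OC(=O)C(O)=C1c1ccccc1 | intermediate
8 | methyl 4-(benzyloxy)-5-oxo-3-phenyl-2,5-dihydrofuran-2-carboxylate (racemic) | COC(=O)C1OC(=O)C(OCc2ccccc2)=C1c1ccccc1 | intermediate
9 | methyl (2R)-4-(benzyloxy)-5-oxo-2-[(6-oxo-6H-pyran-3-yl)methyl]-3-phenyl-2,5-dihydrofuran-2-carboxylate | COC(=O)[C@]1(CC2=COC(=O)C=C2)OC(=O)C(OCc2ccccc2)=C1c1ccccc1 | intermediate
10 | (3S)-3-hydroxyoxolan-2-one ((S)-α-hydroxy-γ-butyrolactone) | O[C@H]1CCOC1=O | starting material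
11 | (3S)-4-methylpentane-1,3,4-triol | OCC[C@H](O)C(C)(C)O | intermediate
12 | 2-[(4S)-2,2,5,5-tetramethyl-1,3-dioxolan-4-yl]ethan-1-ol | OCC[C@H]1C(C)(C)OC(C)(C)O1 | intermediate
13 | 2-[(4S)-2,2,5,5-tetramethyl-1,3-dioxolan-4-yl]acetaldehyde | O=CC[C@H]1C(C)(C)OC(C)(C)O1 | intermediate
14 | (4S)-2,2,5,5-tetramethyl-4-(prop-2-yn-1-yl)-1,3-dioxolane | C#CC[C@H]1C(C)(C)OC(C)(C)O1 | intermediate
15 | lithium acetylide of 14 | [Li]C#CC[C@H]1C(C)(C)OC(C)(C)O1 | intermediate (not isolated)
16 | lithium 3-[(4S)-2,2,5,5-tetramethyl-1,3-dioxolan-4-yl]prop-1-yn-1-olate (ynolate) | [Li]OC#CC[C@H]1C(C)(C)OC(C)(C)O1 | intermediate (not isolated)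
17 | triisopropyl({3-[(4S)-2,2,5,5-tetramethyl-1,3-dioxolan-4-yl]prop-1-yn-1-yl}oxy)silane | CC(C)[Si](OC#CC[C@H]1C(C)(C)OC(C)(C)O1)(C(C)C)C(C)C | intermediate
18 | methyl (2R)-4-(benzyloxy)-5-oxo-2-({3-oxo-7-{[(4S)-2,2,5,5-tetramethyl-1,3-dioxolan-4-yl]methyl}-8-[(triisopropylsilyl)oxy]-2-oxabicyclo[2.2.2]octa-5,7-dien-6-yl}methyl)-3-phenyl-2,5-dihydrofuran-2-carboxylate (both bridgehead diastereomers) | COC(=O)[C@]1(CC2=CC3C(O[Si](C(C)C)(C(C)C)C(C)C)=C(C[C@H]4C(C)(C)OC(C)(C)O4)C2OC3=O)OC(=O)C(OCc2ccccc2)=C1c1ccccc1 | intermediate (not isolated)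
19 | methyl (2R)-4-(benzyloxy)-5-oxo-3-phenyl-2-{[3-{[(4S)-2,2,5,5-tetramethyl-1,3-dioxolan-4-yl]methyl}-4-[(triisopropylsilyl)oxy]phenyl]methyl}-2,5-dihydrofuran-2-carboxylate | COC(=O)[C@]1(Cc2ccc(O[Si](C(C)C)(C(C)C)C(C)C)c(C[C@H]3C(C)(C)OC(C)(C)O3)c2)OC(=O)C(OCc2ccccc2)=C1c1ccccc1 | intermediate
20 | methyl (2R)-4-(benzyloxy)-2-{[3-[(2S)-2,3-dihydroxy-3-methylbutyl]-4-[(triisopropylsilyl)oxy]phenyl]methyl}-5-oxo-3-phenyl-2,5-dihydrofuran-2-carboxylate | COC(=O)[C@]1(Cc2ccc(O[Si](C(C)C)(C(C)C)C(C)C)c(C[C@H](O)C(C)(C)O)c2)OC(=O)C(OCc2ccccc2)=C1c1ccccc1 | intermediate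
21 | methyl (2R)-4-(benzyloxy)-2-{[3-[(2S)-2,3-dihydroxy-3-methylbutyl]-4-hydroxyphenyl]methyl}-5-oxo-3-phenyl-2,5-dihydrofuran-2-carboxylate | COC(=O)[C@]1(Cc2ccc(O)c(C[C@H](O)C(C)(C)O)c2)OC(=O)C(OCc2ccccc2)=C1c1ccccc1 | intermediate
22 | methyl (2R)-2-{[3-[(2S)-2,3-dihydroxy-3-methylbutyl]-4-hydroxyphenyl]methyl}-4-hydroxy-5-oxo-3-phenyl-2,5-dihydrofuran-2-carboxylate | COC(=O)[C@]1(Cc2ccc(O)c(C[C@H](O)C(C)(C)O)c2)OC(=O)C(O)=C1c1ccccc1 | target

**Step count and risks**
Total: 14 steps. Longest linear sequence: 9 steps (10 → 22, steps 6–14).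

Steps most likely to fail:

Step 11 (Proposed new method). The unactivated pyrone may react too slowly, so that silver-induced loss of the siloxyalkyne (protodesilylation to a ketene, capture of the ketenium carbon by a dioxolane oxygen) or attack at pyrone C4 with four-membered ring closure overtakes the cycloaddition. The fallback moves the same ring construction to the ester-activated diene, where it is known chemistry. It sets out from 1 and 17. Coumalic acid is esterified (MeOH, H2SO4) to methyl coumalate F1. With 17 in toluene at 80–110 °C this should give, through bridged adduct F2 and loss of CO2, methyl 3-{[(4S)-2,2,5,5-tetramethyl-1,3-dioxolan-4-yl]methyl}-4-[(triisopropylsilyl)oxy]benzoate F3. Reduction with i-Bu2AlH (CH2Cl2, −78 °C) gives benzylic alcohol F4, and CBr4/PPh3 gives benzylic bromide F5. F5 alkylates the furanolate of 8 (K2CO3, Bu4NBr, toluene, 0 °C) to give 19 together with its C2 epimer F6, and 19 is separated by preparative HPLC. The route is rejoined at 19.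

Step 5 (Proposed new method). Facial discrimination in the ion pair may be weak, because the furanolate is flat and has no second binding group near C2. The fallback uses resolution in place of asymmetric induction. It sets out from 8 and 3. Alkylation under achiral phase transfer (K2CO3, Bu4NBr, toluene, 0 °C) gives the racemic alkylation product F7. Preparative chromatography on a polysaccharide chiral stationary phase separates it into 9 and the (2S) enantiomer F8, which is set aside. The route is rejoined at 9.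

Step 10. Oxygen transfer from the peroxide to the acetylide may be incomplete, or the peroxide may be consumed in side reactions, so that little ynolate reaches the silylation. The fallback generates the ynolate from an ester by Kowalski homologation instead of from the alkyne. It sets out from 13. Oxidative esterification (I2, KOH, MeOH, 0 °C) gives methyl 2-[(4S)-2,2,5,5-tetramethyl-1,3-dioxolan-4-yl]acetate F9. LiCHBr2 (from CH2Br2 and lithium 2,2,6,6-tetramethylpiperidide, THF, −78 °C), then LiN(SiMe3)2 and n-BuLi (−78 → 0 °C), convert it through the lithium dibromo enolate F10 into ynolate 16. i-Pr3SiCl silylates 16 on oxygen, and the route is rejoined at 17.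

**Further compounds**
F1 | step 11 | methyl coumalate (methyl 2-oxo-2H-pyran-5-carboxylate) | COC(=O)C1=COC(=O)C=C1
F2 | step 11 | methyl 3-oxo-7-{[(4S)-2,2,5,5-tetramethyl-1,3-dioxolan-4-yl]methyl}-8-[(triisopropylsilyl)oxy]-2-oxabicyclo[2.2.2]octa-5,7-diene-6-carboxylate (bridged adduct) | COC(=O)C1=CC2C(O[Si](C(C)C)(C(C)C)C(C)C)=C(C[C@H]3C(C)(C)OC(C)(C)O3)C1OC2=O
F3 | step 11 | methyl 3-{[(4S)-2,2,5,5-tetramethyl-1,3-dioxolan-4-yl]methyl}-4-[(triisopropylsilyl)oxy]benzoate | COC(=O)c1ccc(O[Si](C(C)C)(C(C)C)C(C)C)c(C[C@H]2C(C)(C)OC(C)(C)O2)c1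
F4 | step 11 | (3-{[(4S)-2,2,5,5-tetramethyl-1,3-dioxolan-4-yl]methyl}-4-[(triisopropylsilyl)oxy]phenyl)methanol | OCc1ccc(O[Si](C(C)C)(C(C)C)C(C)C)c(C[C@H]2C(C)(C)OC(C)(C)O2)c1
F5 | step 11 | {4-(bromomethyl)-2-{[(4S)-2,2,5,5-tetramethyl-1,3-dioxolan-4-yl]methyl}phenoxy}triisopropylsilane | BrCc1ccc(O[Si](C(C)C)(C(C)C)C(C)C)c(C[C@H]2C(C)(C)OC(C)(C)O2)c1
F6 | step 11 | methyl (2S)-4-(benzyloxy)-5-oxo-3-phenyl-2-{[3-{[(4S)-2,2,5,5-tetramethyl-1,3-dioxolan-4-yl]methyl}-4-[(triisopropylsilyl)oxy]phenyl]methyl}-2,5-dihydrofuran-2-carboxylate (C2 epimer of 19) | COC(=O)[C@@]1(Cc2ccc(O[Si](C(C)C)(C(C)C)C(C)C)c(C[C@H]3C(C)(C)OC(C)(C)O3)c2)OC(=O)C(OCc2ccccc2)=C1c1ccccc1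
F7 | step 5 | methyl 4-(benzyloxy)-5-oxo-2-[(6-oxo-6H-pyran-3-yl)methyl]-3-phenyl-2,5-dihydrofuran-2-carboxylate (racemate) | COC(=O)C1(CC2=COC(=O)C=C2)OC(=O)C(OCc2ccccc2)=C1c1ccccc1
F8 | step 5 | methyl (2S)-4-(benzyloxy)-5-oxo-2-[(6-oxo-6H-pyran-3-yl)methyl]-3-phenyl-2,5-dihydrofuran-2-carboxylate | COC(=O)[C@@]1(CC2=COC(=O)C=C2)OC(=O)C(OCc2ccccc2)=C1c1ccccc1
F9 | step 10 | methyl 2-[(4S)-2,2,5,5-tetramethyl-1,3-dioxolan-4-yl]acetate | COC(=O)C[C@H]1C(C)(C)OC(C)(C)O1
F10 | step 10 | lithium 1,1-dibromo-3-[(4S)-2,2,5,5-tetramethyl-1,3-dioxolan-4-yl]prop-1-en-2-olate | [Li]OC(C[C@H]1C(C)(C)OC(C)(C)O1)=C(Br)Br
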